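**Retrosynthetic overview**

1. Target ⇐ Suzuki–Miyaura union at C11–C12 of a bicyclic peroxy-lactone vinyl iodide with a Z-alkenyl boronate; the diene goes in last because it would not survive the peroxidation.
2. 1,2-Dioxane ring (formed second) ⇐ two C–O bonds: the tertiary C6–OOH bond by a catalyst-controlled cobalt-hydride hydroperoxidation of a 1,1-disubstituted alkene (new), then the C3–O bond by 6-exo oxa-Michael addition onto a butenolide.
3. Butenolide ring (formed first) ⇐ Z-olefination/lactonisation of a masked α-hydroxy aldehyde; C4 ⇐ Seebach alkylation of the (S)-lactic acid dioxolanone with a 2-substituted allyl bromide.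
4. Allyl bromide (C5–C11, with C8 from the chiral pool) ⇐ (R)-citronellal by alkyne homologation, carboalumination/iodination, ozonolysis, α-methylenation, reduction and bromination.

Assumption: locants C1–C14 in the "Why" lines follow the target's skeleton (C1 lactone C=O, C3 CH–OO, C4 quaternary lactone carbon, C6 quaternary peroxide carbon, C8 CHMe, C10=C11 and C12=C13 diene, C14 benzylic CH2); (R)-citronellal of at least 96% ee is used.

**Route**

Step 1
Reactants: 1 (R)-citronellal
Product: 2 (4R)-4,8-dimethylnon-7-en-1-yne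
Conditions: dimethyl (1-diazo-2-oxopropyl)phosphonate, K2CO3, MeOH, 0 to 23 °C
Reagents that add atoms: dimethyl (1-diazo-2-oxopropyl)phosphonate, COP(=O)(OC)C(=[N+]=[N-])C(C)=O
Why: Seyferth–Gilbert homologation with the Ohira–Bestmann reagent turns the aldehyde into the terminal alkyne under mild carbonate conditions, and the C8 stereocentre (chiral pool, β to the carbonyl) is not enolisable and stays intact.

Step 2
Reactants: 2 (4R)-4,8-dimethylnon-7-en-1-yne
Product: 4 (1E,4R)-1-iodo-2,4,8-trimethylnona-1,7-diene, via alkenylalane 3 (not isolated)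
Conditions: AlMe3 (2 equiv), Cp2ZrCl2 (0.25 equiv), CH2Cl2, 0 to 23 °C; then I2, THF, −30 to 0 °C
Reagents that add atoms: trimethylaluminium, C[Al](C)C; iodine, II
Why: Negishi zirconium-catalysed carboalumination adds Me and Al syn and regioselectively across the terminal alkyne and iodinolysis goes with retention, so only the E-trisubstituted vinyl iodide (the C10=C11 geometry) forms while the remote trisubstituted alkene is inert.

Step 3
Reactants: 4 (1E,4R)-1-iodo-2,4,8-trimethylnona-1,7-diene
Product: 6 (4R,6E)-7-iodo-4,6-dimethylhept-6-enal, via ozonide 5 (not isolated)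
Conditions: O3, CH2Cl2, −78 °C (Sudan Red 7B end point); then PPh3, −78 to 23 °C
Reagents that add atoms: ozone, [O-][O+]=O
Why: Ozonolysis with reductive work-up, in which electrophilic ozone cleaves the electron-rich trisubstituted alkene much faster than the electron-poor vinyl iodide and PPh3 reduces the ozonide to the aldehyde.

Step 4
Reactants: 6 (4R,6E)-7-iodo-4,6-dimethylhept-6-enal
Product: 7 (4R,6E)-7-iodo-4,6-dimethyl-2-methylidenehept-6-enal
Conditions: aq. HCHO (37%), pyrrolidine (10 mol%), EtCO2H (10 mol%), i-PrOH, 45 °C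
Reagents that add atoms: formaldehyde, C=O
Why: Amine/acid-catalysed Mannich-type α-methylenation (enamine addition to formaldehyde, then elimination) installs the methylene that becomes the C6 1,1-disubstituted alkene, and C8 is not α to the carbonyl so it cannot epimerise.

Step 5
Reactants: 7 (4R,6E)-7-iodo-4,6-dimethyl-2-methylidenehept-6-enal
Product: 8 (4R,6E)-7-iodo-4,6-dimethyl-2-methylidenehept-6-en-1-ol
Conditions: NaBH4, CeCl3·7H2O, MeOH, 0 °C
Reagents that add atoms: none
Why: Luche reduction gives clean 1,2-reduction of the enal to the allylic alcohol without touching the vinyl iodide.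

Step 6
Reactants: 8 (4R,6E)-7-iodo-4,6-dimethyl-2-methylidenehept-6-en-1-ol
Product: 9 (4R,6E)-2-(bromomethyl)-7-iodo-4,6-dimethylhepta-1,6-diene
Conditions: CBr4, PPh3, CH2Cl2, 0 °C
Reagents that add atoms: carbon tetrabromide, BrC(Br)(Br)Br
Why: Appel bromination converts the primary allylic alcohol into the bromide under neutral conditions, and SN2 and SN2′ pathways give the same product because the allyl unit is symmetric.

Step 7
Reactants: 10 (S)-lactic acid; 11 pivalaldehyde
Product: 12 (2S,5S)-2-tert-butyl-5-methyl-1,3-dioxolan-4-one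
Conditions: TsOH·H2O (cat.), H2SO4 (cat.), pentane, reflux, Dean–Stark; crystallisation from pentane at −78 °C
Reagents that add atoms: none
Why: Acid-catalysed acetalisation with azeotropic water removal gives Seebach's cis-dioxolanone, whose tert-butyl acetal centre is fixed by thermodynamic control and crystallisation and stores the lactate chirality.

Step 8
Reactants: 12 (2S,5S)-2-tert-butyl-5-methyl-1,3-dioxolan-4-one; 9 (4R,6E)-2-(bromomethyl)-7-iodo-4,6-dimethylhepta-1,6-diene
Product: 14 (2S,5R)-2-tert-butyl-5-[(4R,6E)-7-iodo-4,6-dimethyl-2-methylidenehept-6-en-1-yl]-5-methyl-1,3-dioxolan-4-one, via lithium enolate 13 (not isolated)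
Conditions: LiN(i-Pr)2, THF, −78 °C; then 9, −78 to −30 °C
Reagents that add atoms: none
Why: Seebach self-regeneration-of-stereocentres alkylation, in which the planar enolate is attacked by the reactive allylic bromide on the face opposite the tert-butyl group, creating the quaternary C4 centre with R configuration (dr expected above 95:5).

Step 9
Reactants: 14 (2S,5R)-2-tert-butyl-5-[(4R,6E)-7-iodo-4,6-dimethyl-2-methylidenehept-6-en-1-yl]-5-methyl-1,3-dioxolan-4-one
Product: 15 (2S,5R)-2-tert-butyl-5-[(4R,6E)-7-iodo-4,6-dimethyl-2-methylidenehept-6-en-1-yl]-5-methyl-1,3-dioxolan-4-ol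
Conditions: i-Bu2AlH (1.1 equiv), CH2Cl2, −78 °C; aq. Rochelle salt
Reagents that add atoms: none
Why: Partial hydride reduction of the lactone-type carbonyl at −78 °C stops at the stable cyclic hemiacetal (lactol, anomer mixture), a masked α-hydroxy aldehyde.

Step 10
Reactants: 15 (2S,5R)-2-tert-butyl-5-[(4R,6E)-7-iodo-4,6-dimethyl-2-methylidenehept-6-en-1-yl]-5-methyl-1,3-dioxolan-4-ol
Product: 18 (5R)-5-[(4R,6E)-7-iodo-4,6-dimethyl-2-methylidenehept-6-en-1-yl]-5-methylfuran-2(5H)-one, via hydroxy aldehyde 16 (not isolated), via Z-hydroxy enoate 17 (not isolated)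
Conditions: (CF3CH2O)2P(O)CH2CO2Me (2.5 equiv), KN(SiMe3)2, 18-crown-6, THF, −78 to 0 °C; then aq. NH4Cl
Reagents that add atoms: methyl bis(2,2,2-trifluoroethyl)phosphonoacetate, COC(=O)CP(=O)(OCC(F)(F)F)OCC(F)(F)F
Why: Under base the lactol opens and loses pivalaldehyde, Still–Gennari Horner–Wadsworth–Emmons olefination of the freed aldehyde gives the Z-enoate, and the tertiary alkoxide lactonises onto the cis ester to the butenolide, with quaternary C4 unable to epimerise.

Step 11
Reactants: 18 (5R)-5-[(4R,6E)-7-iodo-4,6-dimethyl-2-methylidenehept-6-en-1-yl]-5-methylfuran-2(5H)-one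
Product: 20 (3R,4aR,7aR)-3-[(2S,4E)-5-iodo-2,4-dimethylpent-4-en-1-yl]-3,4a-dimethyltetrahydrofuro[3,2-c][1,2]dioxin-6(3H)-one, via hydroperoxide 19 (not isolated)
Conditions: N,N′-bis(3,5-di-tert-butylsalicylidene)-trans-1,2-cyclohexanediaminocobalt, C36H52CoN2O2 (5 mol%, enantiomer chosen for the C6 configuration of 19), N-fluoro-2,4,6-trimethylpyridinium triflate (1.5 equiv), PhSiH3 (1.2 equiv), H2O2 (dry Et2O solution, 5 equiv), PhCF3, 0 °C; aqueous wash; then Et2NH (0.5 equiv), CF3CH2OH, 23 °C; chromatography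
Reagents that add atoms: hydrogen peroxide, OO
Why: Proposed new method: a cobalt hydride (from the trivalent cobalt fluoride and PhSiH3) transfers a hydrogen atom to the least hindered, electron-rich 1,1-disubstituted alkene, the tertiary C6 radical is captured by the chiral divalent cobalt–salen and oxidised to a tetravalent alkylcobalt, and hydrogen peroxide (an α-effect O-nucleophile) displaces cobalt with inversion inside the chiral pocket, which must distinguish the methyl, the β-branched C7 arm and the neopentyl-type C5 arm to give the 6R tertiary C–OOH bond; hydroperoxide 19 then closes the 1,2-dioxane by the known amine-mediated 6-exo oxa-Michael addition to the butenolide, which can only give the cis-fused ring and so sets C3 from C4; the closest known reactions are cobalt–salen MHAT/radical-polar-crossover hydroalkoxylations of alkenes with alcohols (not yet with hydroperoxides) and the stereorandom Mukaiyama–Isayama hydroperoxysilylation followed by base-mediated peroxide oxa-Michael cyclisation.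

Step 12
Reactants: 21 4,4,5,5-tetramethyl-2-(prop-1-en-2-yl)-1,3,2-dioxaborolane; 22 allylbenzene
Product: 23 4,4,5,5-tetramethyl-2-[(2Z)-4-phenylbut-2-en-2-yl]-1,3,2-dioxaborolane
Conditions: second-generation Grubbs catalyst RuCl2(H2IMes)(PCy3)(=CHPh) (5 mol%), 1,4-benzoquinone (10 mol%), CH2Cl2, 40 °C
Reagents that add atoms: none
Why: Olefin cross-metathesis of the 1,1-disubstituted vinyl boronate with a terminal alkene is driven by loss of ethene and gives the thermodynamically preferred trisubstituted isomer with the bulky boronate trans to the benzyl group (Z by CIP), which is the C12=C13 geometry needed.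

Step 13
Reactants: 20 (3R,4aR,7aR)-3-[(2S,4E)-5-iodo-2,4-dimethylpent-4-en-1-yl]-3,4a-dimethyltetrahydrofuro[3,2-c][1,2]dioxin-6(3H)-one; 23 4,4,5,5-tetramethyl-2-[(2Z)-4-phenylbut-2-en-2-yl]-1,3,2-dioxaborolane
Product: 24 (3R,4aR,7aR)-3-[(2S,4E,6E)-2,4,6-trimethyl-8-phenylocta-4,6-dien-1-yl]-3,4a-dimethyltetrahydrofuro[3,2-c][1,2]dioxin-6(3H)-one
Conditions: Pd(dppf)Cl2 (5 mol%), aq. K3PO4 (3 equiv), THF, 23 °C, degassed, dark
Reagents that add atoms: none
Why: Suzuki–Miyaura coupling of an alkenyl iodide with an alkenyl boronate proceeds with retention at both sp2 carbons to give the E,E-diene at room temperature, conditions under which dialkyl peroxides and the lactone are expected to survive.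

**Compound list**

1 | (R)-citronellal, (3R)-3,7-dimethyloct-6-enal | C[C@H](CCC=C(C)C)CC=O | starting material
2 | (4R)-4,8-dimethylnon-7-en-1-yne | C#CC[C@H](C)CCC=C(C)C | intermediate
3 | dimethyl[(1E,4R)-2,4,8-trimethylnona-1,7-dien-1-yl]alumane | C[Al](C)/C=C(\C)C[C@H](C)CCC=C(C)C | intermediate
4 | (1E,4R)-1-iodo-2,4,8-trimethylnona-1,7-diene | I/C=C(\C)C[C@H](C)CCC=C(C)C | intermediate
5 | 3-[(3R,5E)-6-iodo-3,5-dimethylhex-5-en-1-yl]-5,5-dimethyl-1,2,4-trioxolane (ozonide, both epimers at the ring CH) | I/C=C(\C)C[C@H](C)CCC1OOC(C)(C)O1 | intermediate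
6 | (4R,6E)-7-iodo-4,6-dimethylhept-6-enal | I/C=C(\C)C[C@H](C)CCC=O | intermediate
7 | (4R,6E)-7-iodo-4,6-dimethyl-2-methylidenehept-6-enal | I/C=C(\C)C[C@H](C)CC(=C)C=O | intermediate
8 | (4R,6E)-7-iodo-4,6-dimethyl-2-methylidenehept-6-en-1-ol | I/C=C(\C)C[C@H](C)CC(=C)CO | intermediate
9 | (4R,6E)-2-(bromomethyl)-7-iodo-4,6-dimethylhepta-1,6-diene | I/C=C(\C)C[C@H](C)CC(=C)CBr | intermediate
10 | (S)-lactic acid | C[C@H](O)C(=O)O | starting material
11 | pivalaldehyde, 2,2-dimethylpropanal | CC(C)(C)C=O | starting material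
12 | (2S,5S)-2-tert-butyl-5-methyl-1,3-dioxolan-4-one (cis) | C[C@@H]1O[C@H](C(C)(C)C)OC1=O | intermediate
13 | lithium (2S)-2-tert-butyl-5-methyl-1,3-dioxol-4-olate | [Li+].CC1=C([O-])O[C@@H](C(C)(C)C)O1 | intermediate
14 | (2S,5R)-2-tert-butyl-5-[(4R,6E)-7-iodo-4,6-dimethyl-2-methylidenehept-6-en-1-yl]-5-methyl-1,3-dioxolan-4-one | I/C=C(\C)C[C@H](C)CC(=C)C[C@@]1(C)O[C@H](C(C)(C)C)OC1=O | intermediate
15 | (2S,5R)-2-tert-butyl-5-[(4R,6E)-7-iodo-4,6-dimethyl-2-methylidenehept-6-en-1-yl]-5-methyl-1,3-dioxolan-4-ol (both anomers at C4 of the ring) | I/C=C(\C)C[C@H](C)CC(=C)C[C@@]1(C)O[C@H](C(C)(C)C)OC1O | intermediate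
16 | (2R,6R,8E)-2-hydroxy-9-iodo-2,6,8-trimethyl-4-methylidenenon-8-enal | I/C=C(\C)C[C@H](C)CC(=C)C[C@@](C)(O)C=O | intermediate
17 | methyl (2Z,4R,8R,10E)-4-hydroxy-11-iodo-4,8,10-trimethyl-6-methylideneundeca-2,10-dienoate | I/C=C(\C)C[C@H](C)CC(=C)C[C@@](C)(O)/C=C\C(=O)OC | intermediate
18 | (5R)-5-[(4R,6E)-7-iodo-4,6-dimethyl-2-methylidenehept-6-en-1-yl]-5-methylfuran-2(5H)-one | I/C=C(\C)C[C@H](C)CC(=C)C[C@@]1(C)OC(=O)C=C1 | intermediate
19 | (5R)-5-[(2R,4S,6E)-2-hydroperoxy-7-iodo-2,4,6-trimethylhept-6-en-1-yl]-5-methylfuran-2(5H)-one | I/C=C(\C)C[C@H](C)C[C@@](C)(OO)C[C@@]1(C)OC(=O)C=C1 | intermediate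
20 | (3R,4aR,7aR)-3-[(2S,4E)-5-iodo-2,4-dimethylpent-4-en-1-yl]-3,4a-dimethyltetrahydrofuro[3,2-c][1,2]dioxin-6(3H)-one (cis-fused 1,2-dioxane/γ-lactone) | I/C=C(\C)C[C@H](C)C[C@]1(C)C[C@@]2(C)OC(=O)C[C@H]2OO1 | intermediate
21 | 4,4,5,5-tetramethyl-2-(prop-1-en-2-yl)-1,3,2-dioxaborolane (isopropenylboronic acid pinacol ester) | CC(=C)B1OC(C)(C)C(C)(C)O1 | starting material
22 | allylbenzene | C=CCc1ccccc1 | starting material
23 | 4,4,5,5-tetramethyl-2-[(2Z)-4-phenylbut-2-en-2-yl]-1,3,2-dioxaborolane | C/C(=C\Cc1ccccc1)B1OC(C)(C)C(C)(C)O1 | intermediate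
24 | (3R,4aR,7aR)-3-[(2S,4E,6E)-2,4,6-trimethyl-8-phenylocta-4,6-dien-1-yl]-3,4a-dimethyltetrahydrofuro[3,2-c][1,2]dioxin-6(3H)-one | CC(=C\Cc1ccccc1)/C=C(\C)C[C@H](C)C[C@]1(C)C[C@@]2(C)OC(=O)C[C@H]2OO1 | target

**Step count and risks**

Total step count: 13. Longest linear sequence: 11 steps from (R)-citronellal (steps 1–6, 8–11 and 13).

Steps most likely to fail:

Step 11 (the new step). Cobalt may decompose hydrogen peroxide or the product hydroperoxide. Facial control at C6 may be poor, since the radical carries a methyl and two CH2 arms; both catalyst antipodes are screened once and the matched one is kept. The cobalt hydride may also attack the vinyl iodide or the butenolide. The fallback uses known chemistry and sets out from 18. Mukaiyama–Isayama hydroperoxysilylation [Co(thd)2, bis(2,2,6,6-tetramethylheptane-3,5-dionato)cobalt (cat.), O2 (1 atm), Et3SiH, ClCH2CH2Cl, 23 °C] gives, without stereocontrol at C6, the (2R)-triethylsilyl peroxide F1 and the (2S)-triethylsilyl peroxide F2 in about equal amounts. HCl in MeOH at 0 °C removes silicon to give hydroperoxide 19 and its C6 epimer, the (2S)-hydroperoxide F3. Et2NH in CF3CH2OH then closes both to 20 and the 6-epi bicyclic peroxide F4, which are diastereomers and are separated on silica. The route is rejoined at 20, at the cost of about half the material.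

Step 13. Zerovalent palladium and phosphine may reduce the peroxide, or the aqueous base may open the β-peroxy lactone by retro-oxa-Michael reaction. The fallback is a palladium-free, base-free, copper-mediated Stille-type coupling that sets out from 23 and 20. Boronate 23 is converted with retention (NaOH, I2, THF, 0 °C) into the vinyl iodide (E)-(3-iodobut-2-en-1-yl)benzene F5. Iodine–lithium exchange (t-BuLi, Et2O, −78 °C) and quenching with Bu3SnCl give the stannane tributyl[(2E)-4-phenylbut-2-en-2-yl]stannane F6. F6 couples with 20 under copper thiophene-2-carboxylate, Cu(O2CC4H3S) (1.5 equiv), in N-methylpyrrolidone at 0 to 23 °C, and the route is rejoined at 24.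

Step 10. The lactol may open sluggishly, the released pivalaldehyde consumes phosphonate, and Z-selectivity or lactonisation may be incomplete. The fallback sets out from 14 and replaces the intermolecular olefination by an acylation/intramolecular Wittig sequence. LiBH4 (THF, 0 to 23 °C) reduces the dioxolanone to the diol (2R,6R,8E)-9-iodo-2,6,8-trimethyl-4-methylidenenon-8-ene-1,2-diol F7. Selective oxidation of the primary alcohol (TEMPO, PhI(OAc)2, CH2Cl2) gives hydroxy aldehyde 16, this time isolated. Ketenylidenetriphenylphosphorane (Ph3P=C=C=O, toluene, 80 °C) acylates the tertiary hydroxyl to the ester ylide (2R,6R,8E)-9-iodo-2,6,8-trimethyl-4-methylidene-1-oxonon-8-en-2-yl (triphenylphosphoranylidene)acetate F8, which closes by intramolecular Wittig reaction with no E/Z issue. The route is rejoined at 18.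

**Further compounds**

F1 | step 11 | (5R)-5-[(2R,4S,6E)-7-iodo-2,4,6-trimethyl-2-(triethylsilylperoxy)hept-6-en-1-yl]-5-methylfuran-2(5H)-one | I/C=C(\C)C[C@H](C)C[C@@](C)(OO[Si](CC)(CC)CC)C[C@@]1(C)OC(=O)C=C1
F2 | step 11 | (5R)-5-[(2S,4S,6E)-7-iodo-2,4,6-trimethyl-2-(triethylsilylperoxy)hept-6-en-1-yl]-5-methylfuran-2(5H)-one | I/C=C(\C)C[C@H](C)C[C@](C)(OO[Si](CC)(CC)CC)C[C@@]1(C)OC(=O)C=C1
F3 | step 11 | (5R)-5-[(2S,4S,6E)-2-hydroperoxy-7-iodo-2,4,6-trimethylhept-6-en-1-yl]-5-methylfuran-2(5H)-one | I/C=C(\C)C[C@H](C)C[C@](C)(OO)C[C@@]1(C)OC(=O)C=C1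
F4 | step 11 | (3S,4aR,7aR)-3-[(2S,4E)-5-iodo-2,4-dimethylpent-4-en-1-yl]-3,4a-dimethyltetrahydrofuro[3,2-c][1,2]dioxin-6(3H)-one | I/C=C(\C)C[C@H](C)C[C@@]1(C)C[C@@]2(C)OC(=O)C[C@H]2OO1
F5 | step 13 | (E)-(3-iodobut-2-en-1-yl)benzene | C/C(I)=C\Cc1ccccc1
F6 | step 13 | tributyl[(2E)-4-phenylbut-2-en-2-yl]stannane | C/C(=C\Cc1ccccc1)[Sn](CCCC)(CCCC)CCCC
F7 | step 10 | (2R,6R,8E)-9-iodo-2,6,8-trimethyl-4-methylidenenon-8-ene-1,2-diol | I/C=C(\C)C[C@H](C)CC(=C)C[C@@](C)(O)CO
F8 | step 10 | (2R,6R,8E)-9-iodo-2,6,8-trimethyl-4-methylidene-1-oxonon-8-en-2-yl (triphenylphosphoranylidene)acetate | I/C=C(\C)C[C@H](C)CC(=C)C[C@](C)(C=O)OC(=O)C=P(c1ccccc1)(c1ccccc1)c1ccccc1
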